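**Strategy**

Cardopatine is cut back to cyclobutanecarboxylic acid: C1 of the four-membered ring carries the carboxyl carbon that will become one alkyne, and its two neighbours, the ring methylenes C2 and C4, are enantiotopic. A ligand-controlled palladium-catalysed C–H alkynylation of the derived N-aryl amide replaces one C2–H by a silyl-capped alkyne, so a single operation forges the C2–C(sp) bond, breaks the mirror symmetry and fixes C2. Its substrate is the achiral N-[2,3,5,6-tetrafluoro-4-(trifluoromethyl)phenyl]amide of cyclobutanecarboxylic acid, paired with (bromoethynyl)triisopropylsilane. Inversion of C1 to trans, one-carbon homologation of the carboxyl group and two successive Sonogashira couplings with 5-bromo-2,2'-bithiophene finish the (1R,2R) target.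

Key step: step 3

The acetamido-oxazoline ligand of step 3, N-[1-(4-benzyl-4,5-dihydro-1,3-oxazol-2-yl)-2,2-dimethylpropyl]acetamide (SMILES CC(=O)NC(C(C)(C)C)C1=NC(Cc2ccccc2)CO1, stereochemistry not shown; a catalyst component made beforehand from tert-leucine and phenylalaninol of like configuration), is defined as the enantiomer that favours the (1S,2R)-cis product, whose inversion at C1 alone gives the (1R,2R)-trans series of the target.

**Route**

Step 1
Reactants: 1 cyclobutanecarbonyl chloride; 2 4-amino-2,3,5,6-tetrafluorobenzotrifluoride
Product: 3 N-[2,3,5,6-tetrafluoro-4-(trifluoromethyl)phenyl]cyclobutanecarboxamide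
Conditions: PhMe, reflux, N2 sweep, no base
Reagents that add atoms: none
Why: Nucleophilic acyl substitution (amide formation from an acid chloride) should proceed even with this weakly nucleophilic polyfluoroaniline once heated, the HCl leaving as gas, and no stereocenter is formed.

Step 2
Reactants: 4 (triisopropylsilyl)acetylene
Product: 5 (bromoethynyl)triisopropylsilane
Conditions: NBS (1.2 equiv), AgNO3 (10 mol %), acetone, rt, dark
Reagents that add atoms: N-bromosuccinimide, O=C1CCC(=O)N1Br
Why: Electrophilic bromination of a terminal alkyne through its silver acetylide (AgNO3-catalysed NBS bromination) is a routine entry to silyl-capped 1-bromoalkynes and creates no stereocenter.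

Step 3
Reactants: 3 N-[2,3,5,6-tetrafluoro-4-(trifluoromethyl)phenyl]cyclobutanecarboxamide; 5 (bromoethynyl)triisopropylsilane
Product: 6 (1S,2R)-N-[2,3,5,6-tetrafluoro-4-(trifluoromethyl)phenyl]-2-[(triisopropylsilyl)ethynyl]cyclobutane-1-carboxamide (cis)
Conditions: Pd(OAc)2 (10 mol %), acetamido-oxazoline ligand (20 mol %, enantiomer giving (1S,2R)-6), Ag2CO3 (1.0 equiv), 5 (1.5 equiv), t-AmOH, 70 °C, N2
Reagents that add atoms: none
Why: Proposed new method: the amide N–H, acidified by the perfluoroaryl group, is deprotonated and binds divalent palladium as an anionic donor, and the acetamido group of the bidentate ligand serves as internal base in a concerted metalation–deprotonation that cleaves one of the two enantiotopic β-C–H bonds (at C2 or C4) to give a cis-fused five-membered palladacycle; oxidative addition of the bromoalkyne to tetravalent palladium and C(sp3)–C(sp) reductive elimination then forge the C2–alkyne bond, with Ag2CO3 taking up the bromide and the proton. The closest known reaction types are the enantioselective β-C–H arylation and vinylation of this amide class with the same ligand family and the non-asymmetric amide-directed β-C–H alkynylation with silyl bromoalkynes, so only the pairing of chiral ligand and alkynyl electrophile is new. No ring is closed in the product, the only cycle formed being the transient palladacycle. C2 is set by the ligand, which tells the C2–H and C4–H bonds apart in the C–H cleavage transition state, and C1 becomes stereogenic as a consequence, its cis relation to C2 being dictated by the palladacycle because the metal can only reach a C–H bond on the ring face that carries the amide. The step needs enantiotopic-group selectivity (ligand), cis diastereoselectivity (palladacycle geometry) and mono-selectivity, the last secured by the bulky triisopropylsilyl alkyne next to the directing group, which should hinder a second metalation at C4, and by the limited charge of bromoalkyne.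

Step 4
Reactants: 6 (1S,2R)-N-[2,3,5,6-tetrafluoro-4-(trifluoromethyl)phenyl]-2-[(triisopropylsilyl)ethynyl]cyclobutane-1-carboxamide
Product: 7 tert-butyl N-[(1S,2R)-2-[(triisopropylsilyl)ethynyl]cyclobutane-1-carbonyl]-N-[2,3,5,6-tetrafluoro-4-(trifluoromethyl)phenyl]carbamate
Conditions: Boc2O (3 equiv), DMAP (0.5 equiv), MeCN, rt → 40 °C
Reagents that add atoms: di-tert-butyl dicarbonate, CC(C)(C)OC(=O)OC(=O)OC(C)(C)C
Why: DMAP-catalysed N-tert-butoxycarbonylation of the acidic anilide N–H (amide activation) twists the amide out of conjugation and turns the aryl carbamate into a leaving group for the next step, leaving C1 and C2 untouched.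

Step 5
Reactants: 7 tert-butyl N-[(1S,2R)-2-[(triisopropylsilyl)ethynyl]cyclobutane-1-carbonyl]-N-[2,3,5,6-tetrafluoro-4-(trifluoromethyl)phenyl]carbamate
Product: 9 methyl (1R,2R)-2-[(triisopropylsilyl)ethynyl]cyclobutane-1-carboxylate (trans), via cis methyl ester 8 (not isolated)
Conditions: NaOMe (3 equiv), MeOH/THF, 0 °C → 50 °C; then 1 M HCl, 0 °C
Reagents that add atoms: sodium methoxide, C[O-].[Na+]
Why: Methoxide should attack the ketone-like acyl carbonyl of the N-acyl carbamate and expel the stabilised aryl carbamate anion (acyl transfer from an activated amide), and the excess base then equilibrates the ester at C1 through its enolate (thermodynamic epimerisation), so that C1 inverts from S to R to relieve the cis 1,2-interaction while the non-acidic propargylic C2 keeps its R configuration.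

Step 6
Reactants: 9 methyl (1R,2R)-2-[(triisopropylsilyl)ethynyl]cyclobutane-1-carboxylate
Product: 10 (1R,2R)-2-[(triisopropylsilyl)ethynyl]cyclobutane-1-carbaldehyde
Conditions: iBu2AlH (1.1 equiv), CH2Cl2, −78 °C; then MeOH, aq. potassium sodium tartrate
Reagents that add atoms: none
Why: Partial reduction of an ester with iBu2AlH at −78 °C should stop at the tetrahedral aluminium hemiacetal, which releases the aldehyde only on work-up, while the silyl alkyne is inert at this temperature and the trans aldehyde is the preferred C1 epimer.

Step 7
Reactants: 10 (1R,2R)-2-[(triisopropylsilyl)ethynyl]cyclobutane-1-carbaldehyde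
Product: 11 (1R,2R)-1-ethynyl-2-[(triisopropylsilyl)ethynyl]cyclobutane
Conditions: dimethyl (1-diazo-2-oxopropyl)phosphonate (1.5 equiv), K2CO3 (2 equiv), MeOH, 0 °C → rt
Reagents that add atoms: dimethyl (1-diazo-2-oxopropyl)phosphonate, CC(=O)C(=[N+]=[N-])P(=O)(OC)OC
Why: The Ohira–Bestmann alkynylation (Seyferth–Gilbert homologation under K2CO3/MeOH) converts the aldehyde into the terminal alkyne through a diazoalkene and a 1,2-hydrogen shift of the alkylidene carbene, under conditions that the triisopropylsilyl alkyne survives and in which any enolisation at C1 can only return the favoured trans isomer.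

Step 8
Reactants: 11 (1R,2R)-1-ethynyl-2-[(triisopropylsilyl)ethynyl]cyclobutane; 12 5-bromo-2,2'-bithiophene
Product: 13 5-{[(1R,2R)-2-[(triisopropylsilyl)ethynyl]cyclobutyl]ethynyl}-2,2'-bithiophene
Conditions: 12 (1.05 equiv), Pd(PPh3)4 (5 mol %), CuI (10 mol %), Et3N/THF, degassed, 50 °C
Reagents that add atoms: none
Why: In this Sonogashira coupling the C–Br bond of the 2-bromothiophene unit adds oxidatively to zerovalent palladium and is joined to the copper acetylide of the only terminal alkyne, while the silyl-capped alkyne cannot form an acetylide and C1 and C2 are not touched.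

Step 9
Reactants: 13 5-{[(1R,2R)-2-[(triisopropylsilyl)ethynyl]cyclobutyl]ethynyl}-2,2'-bithiophene; 12 5-bromo-2,2'-bithiophene
Product: 15 cardopatine, (1R,2R)-1,2-bis[(2,2'-bithiophen-5-yl)ethynyl]cyclobutane, via terminal alkyne 14 (not isolated)
Conditions: Bu4NF (1.2 equiv), THF, 0 °C → rt; then 12 (1.2 equiv), Pd(PPh3)4 (5 mol %), CuI (10 mol %), Et3N, degassed, 50 °C
Reagents that add atoms: none
Why: Fluoride cleaves the C(sp)–Si bond (desilylation) to unveil the second terminal alkyne as a non-volatile bithienyl-substituted intermediate, which is consumed in the same flask by a second Sonogashira coupling with the bromobithiophene, neither event touching C1 or C2.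

**Compound list**

1 | cyclobutanecarbonyl chloride | O=C(Cl)C1CCC1 | starting material
2 | 4-amino-2,3,5,6-tetrafluorobenzotrifluoride | Nc1c(F)c(F)c(C(F)(F)F)c(F)c1F | starting material
3 | N-[2,3,5,6-tetrafluoro-4-(trifluoromethyl)phenyl]cyclobutanecarboxamide | O=C(Nc1c(F)c(F)c(C(F)(F)F)c(F)c1F)C1CCC1 | intermediate
4 | (triisopropylsilyl)acetylene | C#C[Si](C(C)C)(C(C)C)C(C)C | starting material
5 | (bromoethynyl)triisopropylsilane | BrC#C[Si](C(C)C)(C(C)C)C(C)C | intermediate
6 | (1S,2R)-N-[2,3,5,6-tetrafluoro-4-(trifluoromethyl)phenyl]-2-[(triisopropylsilyl)ethynyl]cyclobutane-1-carboxamide (cis) | O=C(Nc1c(F)c(F)c(C(F)(F)F)c(F)c1F)[C@H]1CC[C@H]1C#C[Si](C(C)C)(C(C)C)C(C)C | intermediate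
7 | tert-butyl N-[(1S,2R)-2-[(triisopropylsilyl)ethynyl]cyclobutane-1-carbonyl]-N-[2,3,5,6-tetrafluoro-4-(trifluoromethyl)phenyl]carbamate | CC(C)(C)OC(=O)N(c1c(F)c(F)c(C(F)(F)F)c(F)c1F)C(=O)[C@H]1CC[C@H]1C#C[Si](C(C)C)(C(C)C)C(C)C | intermediate
8 | methyl (1S,2R)-2-[(triisopropylsilyl)ethynyl]cyclobutane-1-carboxylate (cis, not isolated) | COC(=O)[C@H]1CC[C@H]1C#C[Si](C(C)C)(C(C)C)C(C)C | intermediate
9 | methyl (1R,2R)-2-[(triisopropylsilyl)ethynyl]cyclobutane-1-carboxylate (trans) | COC(=O)[C@@H]1CC[C@H]1C#C[Si](C(C)C)(C(C)C)C(C)C | intermediate
10 | (1R,2R)-2-[(triisopropylsilyl)ethynyl]cyclobutane-1-carbaldehyde | O=C[C@@H]1CC[C@H]1C#C[Si](C(C)C)(C(C)C)C(C)C | intermediate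
11 | (1R,2R)-1-ethynyl-2-[(triisopropylsilyl)ethynyl]cyclobutane | C#C[C@@H]1CC[C@H]1C#C[Si](C(C)C)(C(C)C)C(C)C | intermediate
12 | 5-bromo-2,2'-bithiophene | Brc1ccc(-c2cccs2)s1 | starting material
13 | 5-{[(1R,2R)-2-[(triisopropylsilyl)ethynyl]cyclobutyl]ethynyl}-2,2'-bithiophene | CC(C)[Si](C#C[C@@H]1CC[C@H]1C#Cc1ccc(-c2cccs2)s1)(C(C)C)C(C)C | intermediate
14 | 5-{[(1R,2R)-2-ethynylcyclobutyl]ethynyl}-2,2'-bithiophene (not isolated) | C#C[C@@H]1CC[C@H]1C#Cc1ccc(-c2cccs2)s1 | intermediate
15 | cardopatine, (1R,2R)-1,2-bis[(2,2'-bithiophen-5-yl)ethynyl]cyclobutane | C(#C[C@@H]1CC[C@H]1C#Cc1ccc(-c2cccs2)s1)c1ccc(-c2cccs2)s1 | target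

**Step count and risks**

Total step count: 9. Longest linear sequence: 8 steps (steps 1 and 3 to 9, from cyclobutanecarbonyl chloride); step 2 is a one-step side branch.

Steps most likely to fail:

1. Step 3. The catalyst may not turn over with the alkynyl electrophile when the chiral ligand is bound, the ligand may discriminate poorly between the C2–H and C4–H bonds, or a second alkynylation may set in. Fallback with known chemistry, in which the absolute configuration comes from separation and not from induction: setting out from 3 and 5, the established non-asymmetric amide-directed β-C–H alkynylation (Pd(OAc)2, an achiral pyridine-type ligand, AgOAc, PhMe, 90 °C) would give racemic cis-N-[2,3,5,6-tetrafluoro-4-(trifluoromethyl)phenyl]-2-[(triisopropylsilyl)ethynyl]cyclobutane-1-carboxamide F1. Preparative chromatography on a chiral stationary phase would then deliver the (1S,2R) enantiomer, at which point the route is rejoined at 6.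

2. Step 5. Methoxide may attack the tert-butoxycarbonyl carbonyl or a ring fluorine of the activated imide instead of the acyl carbonyl, and the equilibration at C1 may stop short of the trans ester. Fallback that separates cleavage from epimerisation: setting out from 7, hydroperoxide cleavage (LiOH, H2O2, THF/H2O, 0 °C; then Na2SO3 and acidification), in which the small and strongly nucleophilic hydroperoxide anion attacks the acyl carbonyl, would give (1S,2R)-2-[(triisopropylsilyl)ethynyl]cyclobutane-1-carboxylic acid F2. Methylation with MeI and K2CO3 in DMF at rt would give the cis ester 8, this time isolated, and a separate treatment with NaOMe in MeOH at 50 °C would epimerise C1 and come back to the route at 9.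

3. Step 6. The aluminium hemiacetal may collapse before the quench, so that the aldehyde is reduced further while ester remains. Fallback by a two-stage redox sequence: setting out from 9, full reduction with LiAlH4 (THF, 0 °C) would give [(1R,2R)-2-[(triisopropylsilyl)ethynyl]cyclobutyl]methanol F3, and oxidation with Dess–Martin periodinane (NaHCO3, CH2Cl2, rt) would return to the route at 10.

**Further compounds**

F1 | step 3 | racemic cis-N-[2,3,5,6-tetrafluoro-4-(trifluoromethyl)phenyl]-2-[(triisopropylsilyl)ethynyl]cyclobutane-1-carboxamide (both enantiomers) | O=C(Nc1c(F)c(F)c(C(F)(F)F)c(F)c1F)[C@H]1CC[C@H]1C#C[Si](C(C)C)(C(C)C)C(C)C.O=C(Nc1c(F)c(F)c(C(F)(F)F)c(F)c1F)[C@@H]1CC[C@@H]1C#C[Si](C(C)C)(C(C)C)C(C)C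
F2 | step 5 | (1S,2R)-2-[(triisopropylsilyl)ethynyl]cyclobutane-1-carboxylic acid | OC(=O)[C@H]1CC[C@H]1C#C[Si](C(C)C)(C(C)C)C(C)C
F3 | step 6 | [(1R,2R)-2-[(triisopropylsilyl)ethynyl]cyclobutyl]methanol | OC[C@@H]1CC[C@H]1C#C[Si](C(C)C)(C(C)C)C(C)C
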